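The ratio of isomer to target, c(isomer)/c(target), is what I followed, since the share asked is one over one plus that ratio.

in all of them: gas 200 mM (held)

| charge | substrate | catalyst | temperature | remark | time |
|---|---|---|---|---|---|
| gamma | 2.8 M | 4 mM | 75 °C | run made earlier |  |
| epsilon | 2.8 M | 4 mM | 100 °C | run made earlier |  |
| north-east | 2.0 M | 4.0 mM | 100 °C |  | 15 d |
| south-west | 2.0 M | 4.0 mM | 80 °C |  | 15 d |
| south-east | 2.0 M | 4.0 mM | 120 °C |  | 15 d |
- gamma (time / d: target / %, isomer of the product / %): 3.00: 20.9, 1.4; 8.00: 37.2, 7.4; 15.0: 39.6, 16.4; 20.0: 39.0, 22.3; 30.0: 33.2, 32.7; 40.0: 30.0, 40.2; 50.0: 28.6, 47.6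
- epsilon (time / d: target / %, isomer of the product / %): 0.833: 13.6, 1.9; 2.50: 27.1, 12.3; 4.00: 30.5, 19.6; 6.00: 28.7, 29.9; 10.0: 25.0, 42.6; 12.0: 25.2, 47.4; 15.0: 24.3, 48.3

(readings scatter by 1 percentage point)
- the flask with the highest share of target in all that became target or isomer of the product ("all alike" if they lie within 1.5 percentage points) (north-east / south-west / south-east / all alike)
- share of target in all that became target or isomer of the product, north-east
- share of target in all that became target or isomer of the product, south-west
- share of target in all that became target or isomer of the product, south-east
- the earlier runs were read with a standard deviation of 1 percentage point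
- at the start none of the gas is in solution

In the gamma run the ratio starts from nothing and rises nearly straight. It reads 0.414 at 15.0 d, a gain of 0.0276 /d. I call this gain per day the climb of the ratio at 75 °C. In the epsilon run the reading at 4.00 d gives a climb of 0.161 /d. At that slope the ratio should reach one after 6.21 d, and target and isomer do cross near 6.00 d. Then the curve bends. The last epsilon reading gives 1.99 at 15.0 d, while the straight line would stand at 2.42, so the curve has fallen below the line. That is a bend and not a level, for the ratio read 1.88 at 12.0 d and was still rising.

I assumed that equal steps of temperature multiply the climb equally, and that the charge of substrate does not matter, which is untested. South-west then climbs 0.0393 /d, and the first answer at 15 d is a ratio of 0.589. I put that back in: it lies below one, and up to one the epsilon readings followed the line, so the line stands and the share is 62.9 %. In north-east the line gives 2.42, past the bend and above the last epsilon reading, so the second round takes that reading, made at the same temperature and time, a share of 33.4 %. South-east has no run at its temperature. I kept epsilon's last ratio, so the same share.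

The forecast gave 34 %, 61 % and 41 % and named south-west, but its ratio “seems to fall with temperature”, where I held mine.

The flask gives south-west first, with 30.7 % in north-east, 59.8 % in south-west and 41.0 % in south-east. Left 150 d, south-west falls to 17.4 %, so its share at 15 d is a point on the way, under kinetic control. Its ratio is 0.672 against my 0.589. South-east parts from me: its ratio is 1.44, below the 1.99 I kept.

    substrate + partner ⇌ target (K = 4.70 /M, k = 0.410 /M/h, Ea = 106 kJ/mol, ΔH = −5.00 kJ/mol)
    substrate + partner ⇌ isomer of the product (K = 12.0 /M, k = 0.00630 /M/h, Ea = 104 kJ/mol, ΔH = −40.0 kJ/mol)
    target + catalyst ⇌ isomer of the product + catalyst, rate k3*[catalyst]*[target] forward; the back reaction follows from the equilibrium constant (k = 2.40 /M/h, Ea = 88.0 kJ/mol)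
    gas ⇌ partner, rate k4*(csat - [partner]) (kL = 0.150 /h)
    (constants at 100 °C)

The neighbour is north-east run at 75 °C, the temperature of gamma. Its climb of 0.0276 /d gives a ratio of 0.414 at 15 d, so a share of 70.7 %. The computed flask gives 71.4 %.

The numbers in the tables are simulated from invented constants, noise included.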